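Locants used below: C1 = CHO, C2 = enal α-carbon, C3–C5 = hydroxypropyl arm (C3–OH), ring = C6 (CH), C7 (alkylidene carbon), C8, C9 (CH2), C10 (C(OH)CH3), C11 (quaternary), side chain C12–C23 with the acetate on C16.
Late disconnections: C16 acetate and C3 silyl ether; C1 aldehyde from a methyl enoate; C13–C14 by B-alkyl Suzuki–Miyaura coupling of a C11 vinyl group with the (E)-vinyl iodide C14–C23 (from geranyl bromide and propargyl alcohol); the (2Z) tetrasubstituted alkene by an intramolecular Horner–Wadsworth–Emmons reaction on a C7 ketone through a temporary C12–O lactone tether.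
Key disconnection at C9–C10 and C6–C7: the ring carries oxygen at C10 and a carbonyl-level carbon at C7 in a 1,4 relationship across C9–C8 (a γ-hydroxy acyl, that is a γ-lactone retron) and C6 is α to C7, so the cyclohexane is the sum of a β-bromo methyl ketone (C10–C11–C6) and an acrylate (C9–C8–C7) joined by SmI2.
The bromo ketone with the quaternary C11 comes from enantioselective cyclopropanation of 6-methyl-3,4-dihydro-2H-pyran and bromonium opening of the cyclopropane, which also frees the C3–C5 arm.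
Ring order: 2-oxabicyclo[4.1.0]heptane (temporary, opened in step 5); γ-lactone and then the C6–C11 cyclohexane in the key step; seven-membered bridging lactone (temporary, opened in step 11).

Key step: step 7

Assumption: the route is written for whichever antipode of Rh2(PTTL)4 delivers the enantiomer of 4 that is drawn.

Step 1
Reactants: 1 methyl 2-methyl-3-oxobutanoate
Product: 2 methyl 2-diazopropanoate
Conditions: p-ABSA, DBU, MeCN, 0 °C to rt
Reagents that add atoms: 4-acetamidobenzenesulfonyl azide (p-ABSA), CC(=O)Nc1ccc(cc1)S(=O)(=O)N=[N+]=[N-]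
Why: Deacylative Regitz diazo transfer: the enolate of the 2-substituted β-keto ester takes up N2 from the sulfonyl azide and loses its acetyl group to the sulfonamide nitrogen, the usual entry to α-alkyl α-diazo esters.

Step 2
Reactants: 2 methyl 2-diazopropanoate; 3 6-methyl-3,4-dihydro-2H-pyran
Product: 4 methyl (1S,6S,7S)-1,7-dimethyl-2-oxabicyclo[4.1.0]heptane-7-carboxylate (ester exo)
Conditions: Rh2(PTTL)4 [dirhodium tetrakis(N-phthaloyl-tert-leucinate)] (0.5 mol %; the antipode that furnishes (1S,6S,7S)-4), 3 (3 equiv), hexanes, −78 °C, slow addition of 2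
Reagents that add atoms: none
Why: Rhodium-carbenoid cyclopropanation of the electron-rich enol ether at −78 °C (which suppresses β-hydride migration of the α-methyl carbenoid) should put the ester exo, anti to the pyran ring, while the chiral carboxylate ligands choose the alkene face, so that the quaternary carbon that becomes C11 is set in this step.

Step 3
Reactants: 4 methyl (1S,6S,7S)-1,7-dimethyl-2-oxabicyclo[4.1.0]heptane-7-carboxylate
Product: 5 [(1S,6S,7R)-1,7-dimethyl-2-oxabicyclo[4.1.0]heptan-7-yl]methanol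
Conditions: LiAlH4, Et2O, 0 °C
Reagents that add atoms: none
Why: LiAlH4 reduction of the ester to the primary alcohol removes the acceptor group, so that the alkoxycyclopropane is no longer a donor–acceptor system and can later be opened at the other bond, and it touches no stereocentre.

Step 4
Reactants: 5 [(1S,6S,7R)-1,7-dimethyl-2-oxabicyclo[4.1.0]heptan-7-yl]methanol
Product: 6 tert-butyl{[(1S,6S,7R)-1,7-dimethyl-2-oxabicyclo[4.1.0]heptan-7-yl]methoxy}dimethylsilane
Conditions: TBSCl, imidazole, DMF, rt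
Reagents that add atoms: tert-butyldimethylsilyl chloride, CC(C)(C)[Si](C)(C)Cl
Why: Routine silylation of the neopentyl-type alcohol gives an ether that is stable to the next steps, offers no 1,5-hydrogen to the C6 radical of step 7 and can be removed later in the presence of the diphenylsilyl ether.

Step 5
Reactants: 6 tert-butyl{[(1S,6S,7R)-1,7-dimethyl-2-oxabicyclo[4.1.0]heptan-7-yl]methoxy}dimethylsilane
Product: 7 (3R,4R)-4-bromo-3-{[tert-butyl(dimethyl)silyl]oxymethyl}-7-hydroxy-3-methylheptan-2-one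
Conditions: NBS, NaHCO3, MeCN/H2O, 0 °C
Reagents that add atoms: N-bromosuccinimide, O=C1CCC(=O)N1Br; water, O
Why: Electrophilic (bromonium) opening of an alkoxycyclopropane: Br+ attacks the less substituted ring-fusion carbon with inversion (the quaternary carbon cannot be attacked from the rear), the bond to the oxygen-bearing carbon breaks and water hydrolyses the oxocarbenium ion to the methyl ketone and the free C3 hydroxyl, and the C–Br configuration is of no consequence because it is erased in step 7.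

Step 6
Reactants: 7 (3R,4R)-4-bromo-3-{[tert-butyl(dimethyl)silyl]oxymethyl}-7-hydroxy-3-methylheptan-2-one
Product: 8 (3R,4R)-4-bromo-3-{[tert-butyl(dimethyl)silyl]oxymethyl}-7-{[tert-butyl(diphenyl)silyl]oxy}-3-methylheptan-2-one
Conditions: TBDPSCl, imidazole, CH2Cl2, 0 °C to rt
Reagents that add atoms: tert-butyldiphenylsilyl chloride, CC(C)(C)[Si](Cl)(c1ccccc1)c1ccccc1
Why: Routine silylation of the only hydroxyl group with the acid-stable tert-butyldiphenylsilyl group removes the acidic hydrogen before the organosamarium chemistry and protects C3–OH until the last step.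

Step 7
Reactants: 8 (3R,4R)-4-bromo-3-{[tert-butyl(dimethyl)silyl]oxymethyl}-7-{[tert-butyl(diphenyl)silyl]oxy}-3-methylheptan-2-one; 9 methyl acrylate
Product: 12 (2S,3R,4S)-3-{[tert-butyl(dimethyl)silyl]oxymethyl}-2-(3-{[tert-butyl(diphenyl)silyl]oxy}propyl)-4-hydroxy-3,4-dimethylcyclohexan-1-one, via bromo γ-lactone 10 (not isolated), via bridged samarium hemiketalate 11 (not isolated)
Conditions: SmI2 (2.2 equiv), 9 (1.1 equiv), t-BuOH (1.0 equiv), THF, −78 to 0 °C; then HMPA (8 equiv), SmI2 (2.5 equiv), 0 °C to rt; air, then aq NH4Cl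
Reagents that add atoms: none
Why: At −78 °C and without HMPA, SmI2 reduces only the ketone, and the samarium ketyl at C10 adds to the β-carbon of methyl acrylate (C9–C10 bond); the adduct radical is reduced and protonated by t-BuOH and the tertiary samarium alkoxide closes the γ-lactone 10 by 5-exo-trig acyl substitution, after which HMPA raises the reducing power so that the secondary C–Br bond is reduced to an organosamarium that attacks the lactone carbonyl (C6–C7 bond) by 6-exo-trig closure to the 7-oxabicyclo[2.2.1]heptane hemiketalate 11, which opens to the 4-hydroxy ketone on work-up. The closest known reaction type is the SmI2-promoted ketone–acrylate (ketyl–olefin) coupling to γ-lactones, sequenced in one flask with the SmI2/HMPA-promoted intramolecular nucleophilic acyl substitution of an alkyl halide on a lactone. C10 is set by Felkin–Anh control in the ketyl addition: the new bond forms anti to the branched C6 substituent of the quaternary C11, with the samarium-bound oxygen beside the C12 CH2OSi group (weak chelation points the same way), which places the C10 oxygen cis to the C11 methyl. C6 is set when the configurationally labile organosamarium closes the bicyclic hemiketalate with its side chain exo, on the side of the oxygen bridge and so cis to the C10 oxygen, and it cannot epimerize as long as C7 is masked as the hemiketalate. The step needs chemoselectivity (ketone before bromide, acylation before protonation), which is secured by the low temperature and the absence of HMPA in the first stage, by only 1.1 equiv of acrylate and 1.0 equiv of t-BuOH, and by the silylation of both hydroxyls.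

Step 8
Reactants: 12 (2S,3R,4S)-3-{[tert-butyl(dimethyl)silyl]oxymethyl}-2-(3-{[tert-butyl(diphenyl)silyl]oxy}propyl)-4-hydroxy-3,4-dimethylcyclohexan-1-one
Product: 13 (2S,3R,4S)-2-(3-{[tert-butyl(diphenyl)silyl]oxy}propyl)-4-hydroxy-3-(hydroxymethyl)-3,4-dimethylcyclohexan-1-one
Conditions: AcOH/THF/H2O (3:1:1), 40 °C
Reagents that add atoms: none
Why: Mild acidic hydrolysis cleaves the tert-butyldimethylsilyl ether selectively because the tert-butyldiphenylsilyl ether is far more stable to acid, and the γ-hydroxy ketone is inert to these conditions.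

Step 9
Reactants: 13 (2S,3R,4S)-2-(3-{[tert-butyl(diphenyl)silyl]oxy}propyl)-4-hydroxy-3-(hydroxymethyl)-3,4-dimethylcyclohexan-1-one
Product: 14 {(1R,2S,6S)-2-(3-{[tert-butyl(diphenyl)silyl]oxy}propyl)-6-hydroxy-1,6-dimethyl-3-oxocyclohexyl}methyl 2-(diethoxyphosphoryl)propanoate (both epimers at the phosphonate carbon)
Conditions: 2-(diethoxyphosphoryl)propanoic acid, EDC·HCl, DMAP, CH2Cl2, 0 °C to rt
Reagents that add atoms: 2-(diethoxyphosphoryl)propanoic acid, CCOP(=O)(OCC)C(C)C(=O)O
Why: Carbodiimide (Steglich) esterification acylates the primary hydroxyl and leaves the tertiary C10 hydroxyl untouched, and the new phosphonate-bearing stereocentre, formed as a mixture, is destroyed in step 10.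

Step 10
Reactants: 14 {(1R,2S,6S)-2-(3-{[tert-butyl(diphenyl)silyl]oxy}propyl)-6-hydroxy-1,6-dimethyl-3-oxocyclohexyl}methyl 2-(diethoxyphosphoryl)propanoate
Product: 15 10-(3-{[tert-butyl(diphenyl)silyl]oxy}propyl)-9-hydroxy-1,5,9-trimethyl-3-oxabicyclo[4.3.1]dec-5-en-4-one (ring stereocentres as in 12; carbonyl C4 cis to C10 across the C5=C6 bond)
Conditions: LiCl, DBU, MeCN, 2 mM, rt to 50 °C
Reagents that add atoms: none
Why: Intramolecular Horner–Wadsworth–Emmons olefination under the mild LiCl/amine conditions: because the ester oxygen is anchored on the C12 methylene of C11, the new seven-membered lactone can hold only a cis double bond, so the carbonyl (future C1) must end cis to C6 and the C2 methyl cis to C8, which fixes the (2Z) geometry of the tetrasubstituted alkene.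

Step 11
Reactants: 15 10-(3-{[tert-butyl(diphenyl)silyl]oxy}propyl)-9-hydroxy-1,5,9-trimethyl-3-oxabicyclo[4.3.1]dec-5-en-4-one
Product: 16 methyl (2Z)-2-[(2R,3R,4S)-2-(3-{[tert-butyl(diphenyl)silyl]oxy}propyl)-4-hydroxy-3-(hydroxymethyl)-3,4-dimethylcyclohexylidene]propanoate
Conditions: K2CO3, MeOH, 0 °C
Reagents that add atoms: methanol, CO
Why: Base-catalysed methanolysis (transesterification) opens the strained bridged lactone to the methyl enoate and the free C12 hydroxyl without touching the alkene geometry fixed in step 10.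

Step 12
Reactants: 16 methyl (2Z)-2-[(2R,3R,4S)-2-(3-{[tert-butyl(diphenyl)silyl]oxy}propyl)-4-hydroxy-3-(hydroxymethyl)-3,4-dimethylcyclohexylidene]propanoate
Product: 17 methyl (2Z)-2-[(2R,3S,4S)-2-(3-{[tert-butyl(diphenyl)silyl]oxy}propyl)-3-formyl-4-hydroxy-3,4-dimethylcyclohexylidene]propanoate
Conditions: DMP (1,1,1-triacetoxy-1,1-dihydro-1,2-benziodoxol-3(1H)-one), NaHCO3, CH2Cl2, 0 °C to rt
Reagents that add atoms: none
Why: Buffered periodinane oxidation converts the primary alcohol into the aldehyde under neutral conditions, which avoids retro-aldol cleavage of the β-hydroxy aldehyde and leaves the tertiary alcohol alone.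

Step 13
Reactants: 17 methyl (2Z)-2-[(2R,3S,4S)-2-(3-{[tert-butyl(diphenyl)silyl]oxy}propyl)-3-formyl-4-hydroxy-3,4-dimethylcyclohexylidene]propanoate
Product: 18 methyl (2Z)-2-[(2R,3S,4S)-2-(3-{[tert-butyl(diphenyl)silyl]oxy}propyl)-3-ethenyl-4-hydroxy-3,4-dimethylcyclohexylidene]propanoate
Conditions: Ph3PCH3Br, KN(SiMe3)2, THF, −78 to 0 °C
Reagents that add atoms: methyltriphenylphosphonium bromide, C[P+](c1ccccc1)(c1ccccc1)c1ccccc1.[Br-]
Why: Wittig methylenation of the non-enolizable neopentyl aldehyde at low temperature installs the C12=C13 vinyl group for the fragment coupling, and the hindered tetrasubstituted enoate does not react with the ylide.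

Step 14
Reactants: 19 prop-2-yn-1-ol; 20 geranyl bromide ((2E)-1-bromo-3,7-dimethylocta-2,6-diene)
Product: 21 (5E)-6,10-dimethylundeca-5,9-dien-2-yn-1-ol
Conditions: CuI (10 mol %), NaI, K2CO3, DMF, rt
Reagents that add atoms: none
Why: Copper-mediated coupling of the terminal alkyne with the primary allylic bromide gives the skipped enyne by direct (SN2) substitution and keeps the (E) geometry of the geranyl unit.

Step 15
Reactants: 21 (5E)-6,10-dimethylundeca-5,9-dien-2-yn-1-ol
Product: 22 (2E,5E)-6,10-dimethylundeca-2,5,9-trien-1-ol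
Conditions: NaAlH2(OCH2CH2OMe)2, THF, 0 °C
Reagents that add atoms: none
Why: Hydroxyl-directed trans-hydroalumination of the propargylic alcohol and protonolysis give the (E)-allylic alcohol only, while the isolated alkenes are inert.

Step 16
Reactants: 22 (2E,5E)-6,10-dimethylundeca-2,5,9-trien-1-ol
Product: 23 [(2R,3R)-3-[(2E)-3,7-dimethylocta-2,6-dien-1-yl]oxiran-2-yl]methanol
Conditions: Ti(OiPr)4 (10 mol %), D-(−)-diethyl tartrate (12 mol %), t-BuOOH, 4 Å molecular sieves, CH2Cl2, −20 °C
Reagents that add atoms: tert-butyl hydroperoxide, CC(C)(C)OO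
Why: Katsuki–Sharpless asymmetric epoxidation acts only on the allylic alkene and, with the D-tartrate ligand, delivers oxygen to the face that gives the (2R,3R)-epoxy alcohol, whose C3 becomes C16 of the target.

Step 17
Reactants: 23 [(2R,3R)-3-[(2E)-3,7-dimethylocta-2,6-dien-1-yl]oxiran-2-yl]methanol
Product: 24 (2S,3R)-2-(chloromethyl)-3-[(2E)-3,7-dimethylocta-2,6-dien-1-yl]oxirane
Conditions: PPh3, CCl4, NaHCO3, reflux
Reagents that add atoms: tetrachloromethane, ClC(Cl)(Cl)Cl
Why: Appel chlorination converts the primary alcohol into the chloride under neutral conditions that leave the epoxide and the alkenes intact.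

Step 18
Reactants: 24 (2S,3R)-2-(chloromethyl)-3-[(2E)-3,7-dimethylocta-2,6-dien-1-yl]oxirane
Product: 25 (3R,5E)-6,10-dimethylundeca-5,9-dien-1-yn-3-ol
Conditions: n-BuLi (3.2 equiv), THF, −78 to −30 °C; aq NH4Cl
Reagents that add atoms: none
Why: Base-induced opening of the 2,3-epoxy chloride to the chloroallylic alkoxide and loss of HCl (an epoxy chloride to propargylic alcohol fragmentation) give the terminal alkyne with the carbinol C–O bond untouched, so the configuration set in step 16 is kept.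

Step 19
Reactants: 25 (3R,5E)-6,10-dimethylundeca-5,9-dien-1-yn-3-ol
Product: 27 (1E,3R,5E)-1-iodo-2,6,10-trimethylundeca-1,5,9-trien-3-ol, via alkenylalane 26 (not isolated)
Conditions: AlMe3 (3 equiv), Cp2ZrCl2 (0.25 equiv), CH2Cl2, 0 °C to rt; then I2, THF, −30 °C
Reagents that add atoms: trimethylaluminium, C[Al](C)C; iodine, II
Why: Zirconium-catalysed Negishi carboalumination adds methyl and aluminium syn across the terminal alkyne with methyl on the internal carbon, and iodinolysis with retention gives the (E)-vinyl iodide.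

Step 20
Reactants: 18 methyl (2Z)-2-[(2R,3S,4S)-2-(3-{[tert-butyl(diphenyl)silyl]oxy}propyl)-3-ethenyl-4-hydroxy-3,4-dimethylcyclohexylidene]propanoate; 27 (1E,3R,5E)-1-iodo-2,6,10-trimethylundeca-1,5,9-trien-3-ol
Product: 29 methyl (2Z)-2-[(2R,3S,4S)-2-(3-{[tert-butyl(diphenyl)silyl]oxy}propyl)-4-hydroxy-3-[(3E,5R,7E)-5-hydroxy-4,8,12-trimethyltrideca-3,7,11-trien-1-yl]-3,4-dimethylcyclohexylidene]propanoate, via B-alkyl-9-BBN borane 28 (not isolated)
Conditions: 9-BBN-H (2.5 equiv), THF, rt; then 27, Pd(dppf)Cl2 (5 mol %), AsPh3, Cs2CO3, DMF/H2O, rt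
Reagents that add atoms: none
Why: Anti-Markovnikov hydroboration of the only monosubstituted alkene followed by B-alkyl Suzuki–Miyaura coupling forms the C13–C14 bond with retention of the (E) geometry of the vinyl iodide and tolerates the ester, the free hydroxyls and the silyl ether.

Step 21
Reactants: 29 methyl (2Z)-2-[(2R,3S,4S)-2-(3-{[tert-butyl(diphenyl)silyl]oxy}propyl)-4-hydroxy-3-[(3E,5R,7E)-5-hydroxy-4,8,12-trimethyltrideca-3,7,11-trien-1-yl]-3,4-dimethylcyclohexylidene]propanoate
Product: 30 (2Z)-2-[(2R,3S,4S)-2-(3-{[tert-butyl(diphenyl)silyl]oxy}propyl)-4-hydroxy-3-[(3E,5R,7E)-5-hydroxy-4,8,12-trimethyltrideca-3,7,11-trien-1-yl]-3,4-dimethylcyclohexylidene]propan-1-ol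
Conditions: iBu2AlH (5 equiv), CH2Cl2, −78 to −20 °C
Reagents that add atoms: none
Why: iBu2AlH reduces the conjugated methyl ester by 1,2-addition to the primary allylic alcohol and leaves the geometry of the tetrasubstituted alkene unchanged.

Step 22
Reactants: 30 (2Z)-2-[(2R,3S,4S)-2-(3-{[tert-butyl(diphenyl)silyl]oxy}propyl)-4-hydroxy-3-[(3E,5R,7E)-5-hydroxy-4,8,12-trimethyltrideca-3,7,11-trien-1-yl]-3,4-dimethylcyclohexylidene]propan-1-ol
Product: 31 (2Z)-2-[(2R,3S,4S)-2-(3-{[tert-butyl(diphenyl)silyl]oxy}propyl)-4-hydroxy-3-[(3E,5R,7E)-5-hydroxy-4,8,12-trimethyltrideca-3,7,11-trien-1-yl]-3,4-dimethylcyclohexylidene]propanal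
Conditions: TEMPO (10 mol %), PhI(OAc)2 (1.2 equiv), CH2Cl2, rt
Reagents that add atoms: none
Why: Oxoammonium (TEMPO) oxidation is selective for the primary allylic alcohol over the secondary C16 and tertiary C10 hydroxyls and stops at the (2Z)-enal.

Step 23
Reactants: 31 (2Z)-2-[(2R,3S,4S)-2-(3-{[tert-butyl(diphenyl)silyl]oxy}propyl)-4-hydroxy-3-[(3E,5R,7E)-5-hydroxy-4,8,12-trimethyltrideca-3,7,11-trien-1-yl]-3,4-dimethylcyclohexylidene]propanal
Product: 32 (2Z)-2-[(2R,3S,4S)-3-[(3E,5R,7E)-5-acetoxy-4,8,12-trimethyltrideca-3,7,11-trien-1-yl]-2-(3-{[tert-butyl(diphenyl)silyl]oxy}propyl)-4-hydroxy-3,4-dimethylcyclohexylidene]propanal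
Conditions: Ac2O, pyridine, DMAP (cat), CH2Cl2, 0 °C
Reagents that add atoms: acetic anhydride, CC(=O)OC(C)=O
Why: Acylation with acetic anhydride occurs only at the secondary C16 hydroxyl because the tertiary C10 hydroxyl is too hindered to react at 0 °C.

Step 24
Reactants: 32 (2Z)-2-[(2R,3S,4S)-3-[(3E,5R,7E)-5-acetoxy-4,8,12-trimethyltrideca-3,7,11-trien-1-yl]-2-(3-{[tert-butyl(diphenyl)silyl]oxy}propyl)-4-hydroxy-3,4-dimethylcyclohexylidene]propanal
Product: 33 (2Z)-2-[(2R,3S,4S)-3-[(3E,5R,7E)-5-acetoxy-4,8,12-trimethyltrideca-3,7,11-trien-1-yl]-4-hydroxy-2-(3-hydroxypropyl)-3,4-dimethylcyclohexylidene]propanal (CNP0421354.1)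
Conditions: HF·pyridine, pyridine, THF, 0 °C to rt
Reagents that add atoms: none
Why: Buffered fluoride cleavage of the primary tert-butyldiphenylsilyl ether frees C3–OH while the allylic acetate, the enal and the tertiary alcohol survive, which gives the target.

Compound list
1 | methyl 2-methyl-3-oxobutanoate | COC(=O)C(C)C(C)=O | starting material
2 | methyl 2-diazopropanoate | COC(=O)C(C)=[N+]=[N-] | intermediate
3 | 6-methyl-3,4-dihydro-2H-pyran | CC1=CCCCO1 | starting material
4 | methyl (1S,6S,7S)-1,7-dimethyl-2-oxabicyclo[4.1.0]heptane-7-carboxylate (ester exo, C7 methyl over the pyran ring) | COC(=O)[C@@]1(C)[C@@H]2CCCO[C@]12C | intermediate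
5 | [(1S,6S,7R)-1,7-dimethyl-2-oxabicyclo[4.1.0]heptan-7-yl]methanol | OC[C@@]1(C)[C@@H]2CCCO[C@]12C | intermediate
6 | tert-butyl{[(1S,6S,7R)-1,7-dimethyl-2-oxabicyclo[4.1.0]heptan-7-yl]methoxy}dimethylsilane | CC(C)(C)[Si](C)(C)OC[C@@]1(C)[C@@H]2CCCO[C@]12C | intermediate
7 | (3R,4R)-4-bromo-3-{[tert-butyl(dimethyl)silyl]oxymethyl}-7-hydroxy-3-methylheptan-2-one | CC(C)(C)[Si](C)(C)OC[C@@](C(C)=O)(C)[C@H](Br)CCCO | intermediate
8 | (3R,4R)-4-bromo-3-{[tert-butyl(dimethyl)silyl]oxymethyl}-7-{[tert-butyl(diphenyl)silyl]oxy}-3-methylheptan-2-one | CC(C)(C)[Si](C)(C)OC[C@@](C(C)=O)(C)[C@H](Br)CCCO[Si](c1ccccc1)(c1ccccc1)C(C)(C)C | intermediate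
9 | methyl acrylate | C=CC(=O)OC | starting material
10 | (5S)-5-[(2R,3R)-3-bromo-1-{[tert-butyl(dimethyl)silyl]oxy}-6-{[tert-butyl(diphenyl)silyl]oxy}-2-methylhexan-2-yl]-5-methyloxolan-2-one (bromo γ-lactone, not isolated) | O=C1CC[C@]([C@](CO[Si](C)(C)C(C)(C)C)(C)[C@H](Br)CCCO[Si](c2ccccc2)(c2ccccc2)C(C)(C)C)(C)O1 | intermediate
11 | 3-{[tert-butyl(dimethyl)silyl]oxymethyl}-2-(3-{[tert-butyl(diphenyl)silyl]oxy}propyl)-3,4-dimethyl-7-oxabicyclo[2.2.1]heptan-1-ol, side chain and C3 methyl exo, present as its samarium alkoxide (bridged hemiketalate, not isolated) | CC(C)(C)[Si](C)(C)OC[C@@]1(C)[C@H](CCCO[Si](c2ccccc2)(c2ccccc2)C(C)(C)C)[C@@]2(O)CC[C@]1(C)O2 | intermediate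
12 | (2S,3R,4S)-3-{[tert-butyl(dimethyl)silyl]oxymethyl}-2-(3-{[tert-butyl(diphenyl)silyl]oxy}propyl)-4-hydroxy-3,4-dimethylcyclohexan-1-one | CC(C)(C)[Si](C)(C)OC[C@@]1(C)[C@H](CCCO[Si](c2ccccc2)(c2ccccc2)C(C)(C)C)C(=O)CC[C@]1(C)O | intermediate
13 | (2S,3R,4S)-2-(3-{[tert-butyl(diphenyl)silyl]oxy}propyl)-4-hydroxy-3-(hydroxymethyl)-3,4-dimethylcyclohexan-1-one | OC[C@@]1(C)[C@H](CCCO[Si](c2ccccc2)(c2ccccc2)C(C)(C)C)C(=O)CC[C@]1(C)O | intermediate
14 | {(1R,2S,6S)-2-(3-{[tert-butyl(diphenyl)silyl]oxy}propyl)-6-hydroxy-1,6-dimethyl-3-oxocyclohexyl}methyl 2-(diethoxyphosphoryl)propanoate (both epimers at the phosphonate carbon) | CCOP(=O)(OCC)C(C)C(=O)OC[C@@]1(C)[C@H](CCCO[Si](c2ccccc2)(c2ccccc2)C(C)(C)C)C(=O)CC[C@]1(C)O | intermediate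
15 | 10-(3-{[tert-butyl(diphenyl)silyl]oxy}propyl)-9-hydroxy-1,5,9-trimethyl-3-oxabicyclo[4.3.1]dec-5-en-4-one, ring stereocentres as in 12, carbonyl cis to C10 across C5=C6 | O=C2OC[C@@]1(C)[C@H](CCCO[Si](c3ccccc3)(c3ccccc3)C(C)(C)C)/C(=C2/C)CC[C@]1(C)O | intermediate
16 | methyl (2Z)-2-[(2R,3R,4S)-2-(3-{[tert-butyl(diphenyl)silyl]oxy}propyl)-4-hydroxy-3-(hydroxymethyl)-3,4-dimethylcyclohexylidene]propanoate | OC[C@@]1(C)[C@H](CCCO[Si](c2ccccc2)(c2ccccc2)C(C)(C)C)/C(=C(/C)C(=O)OC)CC[C@]1(C)O | intermediate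
17 | methyl (2Z)-2-[(2R,3S,4S)-2-(3-{[tert-butyl(diphenyl)silyl]oxy}propyl)-3-formyl-4-hydroxy-3,4-dimethylcyclohexylidene]propanoate | O=C[C@@]1(C)[C@H](CCCO[Si](c2ccccc2)(c2ccccc2)C(C)(C)C)/C(=C(/C)C(=O)OC)CC[C@]1(C)O | intermediate
18 | methyl (2Z)-2-[(2R,3S,4S)-2-(3-{[tert-butyl(diphenyl)silyl]oxy}propyl)-3-ethenyl-4-hydroxy-3,4-dimethylcyclohexylidene]propanoate | C=C[C@@]1(C)[C@H](CCCO[Si](c2ccccc2)(c2ccccc2)C(C)(C)C)/C(=C(/C)C(=O)OC)CC[C@]1(C)O | intermediate
19 | prop-2-yn-1-ol | OCC#C | starting material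
20 | geranyl bromide, (2E)-1-bromo-3,7-dimethylocta-2,6-diene | BrC/C=C(\C)CCC=C(C)C | starting material
21 | (5E)-6,10-dimethylundeca-5,9-dien-2-yn-1-ol | OCC#CC/C=C(\C)CCC=C(C)C | intermediate
22 | (2E,5E)-6,10-dimethylundeca-2,5,9-trien-1-ol | OC/C=C/C/C=C(\C)CCC=C(C)C | intermediate
23 | [(2R,3R)-3-[(2E)-3,7-dimethylocta-2,6-dien-1-yl]oxiran-2-yl]methanol | OC[C@H]1O[C@@H]1C/C=C(\C)CCC=C(C)C | intermediate
24 | (2S,3R)-2-(chloromethyl)-3-[(2E)-3,7-dimethylocta-2,6-dien-1-yl]oxirane | ClC[C@H]1O[C@@H]1C/C=C(\C)CCC=C(C)C | intermediate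
25 | (3R,5E)-6,10-dimethylundeca-5,9-dien-1-yn-3-ol | O[C@H](C/C=C(\C)CCC=C(C)C)C#C | intermediate
26 | dimethyl[(1E,3R,5E)-3-hydroxy-2,6,10-trimethylundeca-1,5,9-trien-1-yl]alane, hydroxyl present as its aluminium alkoxide (not isolated) | O[C@H](C/C=C(\C)CCC=C(C)C)/C(C)=C/[Al](C)C | intermediate
27 | (1E,3R,5E)-1-iodo-2,6,10-trimethylundeca-1,5,9-trien-3-ol | O[C@H](C/C=C(\C)CCC=C(C)C)/C(C)=C/I | intermediate
28 | 9-BBN adduct of 18 with boron on the terminal carbon C13 (B-alkyl-9-borabicyclo[3.3.1]nonane, not isolated) | C1CCC2CCCC1B2CC[C@@]3(C)[C@H](CCCO[Si](c4ccccc4)(c4ccccc4)C(C)(C)C)/C(=C(/C)C(=O)OC)CC[C@]3(C)O | intermediate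
29 | methyl (2Z)-2-[(2R,3S,4S)-2-(3-{[tert-butyl(diphenyl)silyl]oxy}propyl)-4-hydroxy-3-[(3E,5R,7E)-5-hydroxy-4,8,12-trimethyltrideca-3,7,11-trien-1-yl]-3,4-dimethylcyclohexylidene]propanoate | O[C@H](C/C=C(\C)CCC=C(C)C)/C(C)=C/CC[C@@]1(C)[C@H](CCCO[Si](c2ccccc2)(c2ccccc2)C(C)(C)C)/C(=C(/C)C(=O)OC)CC[C@]1(C)O | intermediate
30 | (2Z)-2-[(2R,3S,4S)-2-(3-{[tert-butyl(diphenyl)silyl]oxy}propyl)-4-hydroxy-3-[(3E,5R,7E)-5-hydroxy-4,8,12-trimethyltrideca-3,7,11-trien-1-yl]-3,4-dimethylcyclohexylidene]propan-1-ol | O[C@H](C/C=C(\C)CCC=C(C)C)/C(C)=C/CC[C@@]1(C)[C@H](CCCO[Si](c2ccccc2)(c2ccccc2)C(C)(C)C)/C(=C(/C)CO)CC[C@]1(C)O | intermediate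
31 | (2Z)-2-[(2R,3S,4S)-2-(3-{[tert-butyl(diphenyl)silyl]oxy}propyl)-4-hydroxy-3-[(3E,5R,7E)-5-hydroxy-4,8,12-trimethyltrideca-3,7,11-trien-1-yl]-3,4-dimethylcyclohexylidene]propanal | O[C@H](C/C=C(\C)CCC=C(C)C)/C(C)=C/CC[C@@]1(C)[C@H](CCCO[Si](c2ccccc2)(c2ccccc2)C(C)(C)C)/C(=C(/C)C=O)CC[C@]1(C)O | intermediate
32 | (2Z)-2-[(2R,3S,4S)-3-[(3E,5R,7E)-5-acetoxy-4,8,12-trimethyltrideca-3,7,11-trien-1-yl]-2-(3-{[tert-butyl(diphenyl)silyl]oxy}propyl)-4-hydroxy-3,4-dimethylcyclohexylidene]propanal | CC(=O)O[C@H](C/C=C(\C)CCC=C(C)C)/C(C)=C/CC[C@@]1(C)[C@H](CCCO[Si](c2ccccc2)(c2ccccc2)C(C)(C)C)/C(=C(/C)C=O)CC[C@]1(C)O | intermediate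
33 | (2Z)-2-[(2R,3S,4S)-3-[(3E,5R,7E)-5-acetoxy-4,8,12-trimethyltrideca-3,7,11-trien-1-yl]-4-hydroxy-2-(3-hydroxypropyl)-3,4-dimethylcyclohexylidene]propanal (CNP0421354.1) | CC(=O)O[C@H](C/C=C(\C)CCC=C(C)C)/C(C)=C/CC[C@@]1(C)[C@H](CCCO)/C(=C(/C)C=O)CC[C@]1(C)O | target

Total step count: 24. Longest linear sequence: 18 steps (steps 1–13 and 20–24); the vinyl iodide 27 is made in 6 steps (14–19).

Steps most likely to fail

Step 7 (key step). The second stage is the weak point: the hindered secondary C6 radical or organosamarium may be quenched (1,5-hydrogen transfer from C8, protonation, addition to left-over acrylate) before it acylates the lactone. In the first stage the C–Br bond may be reduced while the ketone is still present, with three-membered ring closure to a cyclopropanol. Facial control at C10 and C6 may also be incomplete. The fallback replaces the acyl substitution by a radical closure on an aldehyde followed by oxidation. From 8, only the first stage is run (SmI2, 9, t-BuOH, THF, −78 °C) and the bromo γ-lactone 10 is isolated. iBu2AlH (1.1 equiv, CH2Cl2, −78 °C) should reduce it to the bromo lactol F1. Its open hydroxy aldehyde form should close by 6-exo radical cyclization of the C6 radical onto the aldehyde (Bu3SnH, AIBN, benzene, 80 °C, slow addition) to the cyclohexane-1,4-diol F2. DMP should then oxidize only the secondary alcohol, which returns the route to 12.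

Step 10. Closure of the strained bridged lactone may be slow, so that intermolecular olefination (oligomers) or base-mediated epimerization at C6 takes over. The fallback gives up the tether and with it the enforced geometry. From 12, an intermolecular Horner–Wadsworth–Emmons reaction with trimethyl 2-phosphonopropionate (NaH, THF, 60 °C) should give the enoate as a mixture of geometrical isomers, from which the methyl (2Z)-enoate silyl ether F3 is separated by chromatography. Hydrolysis of the tert-butyldimethylsilyl ether (AcOH/THF/H2O) then returns the route to 16.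

Step 2. Carbene transfer to the trisubstituted enol ether may show poor facial or exo selectivity, or the carbenoid may be lost by β-hydride migration. The fallback replaces asymmetric catalysis by resolution. From 2 and 3, the bulky achiral catalyst Rh2(O2CCPh3)4, chosen only for conversion and exo selectivity, should give the racemic exo ester F4. LiAlH4 reduces it to the racemic alcohol F5, and the enantiomers are separated by preparative chromatography on a chiral stationary phase, which returns the route to 5.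

Further compounds
F1 | step 7 | (5S)-5-[(2R,3R)-3-bromo-1-{[tert-butyl(dimethyl)silyl]oxy}-6-{[tert-butyl(diphenyl)silyl]oxy}-2-methylhexan-2-yl]-5-methyloxolan-2-ol (bromo lactol, both anomers) | OC1CC[C@]([C@](CO[Si](C)(C)C(C)(C)C)(C)[C@H](Br)CCCO[Si](c2ccccc2)(c2ccccc2)C(C)(C)C)(C)O1
F2 | step 7 | 2-{[tert-butyl(dimethyl)silyl]oxymethyl}-3-(3-{[tert-butyl(diphenyl)silyl]oxy}propyl)-1,2-dimethylcyclohexane-1,4-diol, ring stereocentres as in 12, both epimers at the secondary carbinol | CC(C)(C)[Si](C)(C)OC[C@@]1(C)[C@H](CCCO[Si](c2ccccc2)(c2ccccc2)C(C)(C)C)C(O)CC[C@]1(C)O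
F3 | step 10 | methyl (2Z)-2-[3-{[tert-butyl(dimethyl)silyl]oxymethyl}-2-(3-{[tert-butyl(diphenyl)silyl]oxy}propyl)-4-hydroxy-3,4-dimethylcyclohexylidene]propanoate, ring stereocentres as in 12 | CC(C)(C)[Si](C)(C)OC[C@@]1(C)[C@H](CCCO[Si](c2ccccc2)(c2ccccc2)C(C)(C)C)/C(=C(/C)C(=O)OC)CC[C@]1(C)O
F4 | step 2 | racemic methyl 1,7-dimethyl-2-oxabicyclo[4.1.0]heptane-7-carboxylate, ester exo (4 and its enantiomer) | COC(=O)[C@@]1(C)[C@@H]2CCCO[C@]12C.COC(=O)[C@]1(C)[C@H]2CCCO[C@@]12C
F5 | step 2 | racemic (1,7-dimethyl-2-oxabicyclo[4.1.0]heptan-7-yl)methanol, hydroxymethyl exo (5 and its enantiomer) | OC[C@@]1(C)[C@@H]2CCCO[C@]12C.OC[C@]1(C)[C@H]2CCCO[C@@]12C
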